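Quinone ring B is cut from benzenoid ring A at C4–C4a and C1–C8a. C1 and C4, through which ring B joins ring A, are both oxygenated and C2 bears methoxy. The four carbons and three oxygens of ring B are therefore those of a 3-methoxy-2-siloxyfuran. Ring A becomes a C4a≡C8a aryne that already holds the C8 aryl and C6 methoxy groups. In one operation, [4+2] cycloaddition and opening of the bridged ketal build ring B as a hydroquinone monosilyl ether, one oxidation short of the target. The aryne precursor is an ortho-silylaryl triflate made from a symmetrical dibromophenol.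

Key step: step 7

Remark: atom numbers are those of the target naphthoquinone (C1=O peri to the aryl group on C8, methoxy groups on C2 and C6). The target has no stereocentre, and the hydroxylactone is used as the racemate.
Remark: 2,6-dibromo-4-methoxyphenol is taken as a catalogue compound. Starting from it means the electron-rich veratryl ring never meets an electrophilic halogen source.

Step 1
Reactants: 1 2,6-dibromo-4-methoxyphenol
Product: 4 2-bromo-4-methoxy-6-(trimethylsilyl)phenol, via aryl silyl ether 2 (not isolated), via aryllithium 3 (not isolated)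
Conditions: HMDS (1 equiv), THF, 70 °C, evaporate; n-BuLi (1.05 equiv), THF, −78 °C to rt; aq NH4Cl
Reagents that add atoms: hexamethyldisilazane, C[Si](C)(C)N[Si](C)(C)C
Why: Silylation of the acidic phenol, single bromine–lithium exchange and a 1,3 O-to-C silyl shift (retro-Brook rearrangement) driven by phenoxide formation should desymmetrise 1 cleanly, since both bromines are equivalent, the remaining one sits meta to lithium in 3 and cannot be eliminated, and the phenoxide ring resists further exchange.

Step 2
Reactants: 4 2-bromo-4-methoxy-6-(trimethylsilyl)phenol, 5 3,4-dimethoxyphenylboronic acid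
Product: 6 2-(3,4-dimethoxyphenyl)-4-methoxy-6-(trimethylsilyl)phenol
Conditions: Pd(OAc)2 (3 mol %), SPhos (6 mol %), K3PO4 (3 equiv), toluene/H2O 10:1, 80 °C, degassed
Reagents that add atoms: none
Why: This is a Suzuki–Miyaura coupling of an ortho-bromophenol, in which the bulky electron-rich phosphine speeds oxidative addition of zerovalent palladium into the hindered C–Br bond while the aryl–SiMe3 bond is inert in the absence of fluoride.

Step 3
Reactants: 6 2-(3,4-dimethoxyphenyl)-4-methoxy-6-(trimethylsilyl)phenol
Product: 7 2-(3,4-dimethoxyphenyl)-4-methoxy-6-(trimethylsilyl)phenyl trifluoromethanesulfonate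
Conditions: Tf2O (1.2 equiv), pyridine (3 equiv), CH2Cl2, 0 °C
Reagents that add atoms: trifluoromethanesulfonic anhydride, O=S(=O)(OS(=O)(=O)C(F)(F)F)C(F)(F)F
Why: O-Sulfonylation of a phenol with triflic anhydride under pyridine buffering, the usual last step towards ortho-silylaryl triflates, keeps strong acid out of the medium so that the C–Si bond is not protonolysed.

Step 4
Reactants: 8 3-hydroxydihydrofuran-2(3H)-one (alpha-hydroxy-gamma-butyrolactone)
Product: 10 3-hydroxyfuran-2(5H)-one, via keto lactone 9 (not isolated)
Conditions: DMP (1.2 equiv), CH2Cl2, 0 °C to rt; Et2O, filter through SiO2, evaporate with toluene; use at once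
Reagents that add atoms: none
Why: Dess–Martin oxidation of a secondary alpha-hydroxy ester under neutral, water-free conditions gives 9, which tautomerises to the conjugated enol 10, and the non-aqueous work-up avoids loss of the small water-soluble product.

Step 5
Reactants: 10 3-hydroxyfuran-2(5H)-one
Product: 11 3-methoxyfuran-2(5H)-one
Conditions: TMSCHN2 (1.2 equiv), toluene/MeOH 4:1, 0 °C
Reagents that add atoms: (trimethylsilyl)diazomethane, C[Si](C)(C)C=[N+]=[N-]
Why: This is O-methylation of an acidic enol with a diazoalkane: 10 protonates the reagent, methanol removes the silyl group, and the methyldiazonium ion is captured at the enol oxygen in a base-free medium that suppresses aldol self-condensation.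

Step 6
Reactants: 11 3-methoxyfuran-2(5H)-one
Product: 12 2-(tert-butyldimethylsilyloxy)-3-methoxyfuran
Conditions: TBSOTf (1.1 equiv), Et3N (1.5 equiv), CH2Cl2, 0 °C; pentane, cold aq NaHCO3; bulb-to-bulb distillation
Reagents that add atoms: tert-butyldimethylsilyl trifluoromethanesulfonate, CC(C)(C)[Si](C)(C)OS(=O)(=O)C(F)(F)F
Why: This is soft enolisation of a butenolide (silyl dienol ether formation): the silyl triflate silylates the lactone carbonyl oxygen and Et3N removes a C5 proton, with the gain of furan aromaticity as driving force.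

Step 7
Reactants: 7 2-(3,4-dimethoxyphenyl)-4-methoxy-6-(trimethylsilyl)phenyl trifluoromethanesulfonate, 12 2-(tert-butyldimethylsilyloxy)-3-methoxyfuran
Product: 15 4-(tert-butyldimethylsilyloxy)-5-(3,4-dimethoxyphenyl)-3,7-dimethoxynaphthalen-1-ol, via aryne 13 (not isolated), via oxabicycle 14 (not isolated)
Conditions: 12 (3 equiv), CsF (2.5 equiv), MeCN/toluene 1:1, rt, N2; filter; PPTS (10 mol %), CH2Cl2, rt
Reagents that add atoms: none
Why: Fluoride attacks the unhindered SiMe3 group of 7, triflate departs, and the strained in-plane π bond of aryne 13 adds across C2 and C5 of the electron-rich furan 12 in a concerted but asynchronous [4+2] cycloaddition in which C4–C4a forms ahead of C1–C8a. In oxabicycle 14 the bridge C1–O bond then ionises with the help of the siloxy oxygen (PPTS completes this), and loss of the C4 bridgehead proton aromatises ring B to naphthol 15. The closest known reaction type is the aryne Diels–Alder reaction of 2-alkoxy- and 2-siloxyfurans with isomerisation of the 1,4-epoxides to 4-oxygenated 1-naphthols. Ring B closes by intermolecular suprafacial [π4s+π2s] annulation, and the two bridgehead stereocentres of 14 arise as a racemate and vanish on aromatisation, so no stereocontrol is needed. The step needs one orientation: the unsubstituted C5 of 12, the most nucleophilic and least hindered diene terminus, must bond to C4a, which is favoured because the twisted C8 aryl group shields C8a and its weak σ-withdrawal makes the remote carbon C4a the more electrophilic one, while the C6 methoxy group has little influence; the bias is moderate, and a minor isomer would be removed by chromatography. It also needs fluoride to choose C–SiMe3 over the hindered O–SiMe2t-Bu group, which sparingly soluble CsF in MeCN/toluene and an excess of 12 should secure, and any hydroquinone formed by silyl loss converges on 16 in step 8.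

Step 8
Reactants: 15 4-(tert-butyldimethylsilyloxy)-5-(3,4-dimethoxyphenyl)-3,7-dimethoxynaphthalen-1-ol
Product: 16 8-(3,4-dimethoxyphenyl)-2,6-dimethoxynaphthalene-1,4-dione
Conditions: PhI(OAc)2 (1.1 equiv), MeCN/H2O 4:1, 0 °C
Reagents that add atoms: none
Why: This is oxidation of a para-oxygenated naphthol with a trivalent iodine reagent: ligand exchange at the free hydroxyl, two-electron oxidation and loss of silicon from the silyloxocarbenium ion to water give the quinone, and the naphthol is so much easier to oxidise than the veratryl ring that the latter should stay untouched.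

Compound list
1 | 2,6-dibromo-4-methoxyphenol | COc1cc(Br)c(O)c(Br)c1 | starting material
2 | (2,6-dibromo-4-methoxyphenoxy)trimethylsilane | COc1cc(Br)c(O[Si](C)(C)C)c(Br)c1 | intermediate
3 | [3-bromo-5-methoxy-2-(trimethylsilyloxy)phenyl]lithium | COc1cc(Br)c(O[Si](C)(C)C)c([Li])c1 | intermediate
4 | 2-bromo-4-methoxy-6-(trimethylsilyl)phenol | COc1cc(Br)c(O)c([Si](C)(C)C)c1 | intermediate
5 | 3,4-dimethoxyphenylboronic acid | COc1ccc(B(O)O)cc1OC | starting material
6 | 2-(3,4-dimethoxyphenyl)-4-methoxy-6-(trimethylsilyl)phenol | COc1cc(-c2ccc(OC)c(OC)c2)c(O)c([Si](C)(C)C)c1 | intermediate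
7 | 2-(3,4-dimethoxyphenyl)-4-methoxy-6-(trimethylsilyl)phenyl trifluoromethanesulfonate | C[Si](C)(C)c1cc(OC)cc(-c2ccc(OC)c(OC)c2)c1OS(=O)(=O)C(F)(F)F | intermediate
8 | 3-hydroxydihydrofuran-2(3H)-one (alpha-hydroxy-gamma-butyrolactone, racemic) | OC1CCOC1=O | starting material
9 | dihydrofuran-2,3-dione | O=C1CCOC1=O | intermediate
10 | 3-hydroxyfuran-2(5H)-one | OC1=CCOC1=O | intermediate
11 | 3-methoxyfuran-2(5H)-one | COC1=CCOC1=O | intermediate
12 | 2-(tert-butyldimethylsilyloxy)-3-methoxyfuran | COc1ccoc1O[Si](C)(C)C(C)(C)C | intermediate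
13 | 3-(3,4-dimethoxyphenyl)-5-methoxybenzyne | COC1=CC#CC(=C1)c1ccc(OC)c(OC)c1 | intermediate
14 | 1-(tert-butyldimethylsilyloxy)-8-(3,4-dimethoxyphenyl)-2,6-dimethoxy-1,4-dihydro-1,4-epoxynaphthalene (racemic) | COC1=CC2OC1(O[Si](C)(C)C(C)(C)C)c1c2cc(OC)cc1-c1ccc(OC)c(OC)c1 | intermediate
15 | 4-(tert-butyldimethylsilyloxy)-5-(3,4-dimethoxyphenyl)-3,7-dimethoxynaphthalen-1-ol | COc1cc(O)c2cc(OC)cc(-c3ccc(OC)c(OC)c3)c2c1O[Si](C)(C)C(C)(C)C | intermediate
16 | 8-(3,4-dimethoxyphenyl)-2,6-dimethoxynaphthalene-1,4-dione | COC1=CC(=O)c2cc(OC)cc(-c3ccc(OC)c(OC)c3)c2C1=O | target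

Total step count: 8 (convergent).
Longest linear sequence: 5 steps (1, 2, 3, 7, 8). The furan arm (4, 5, 6, 7, 8) is equally long.

Steps most likely to fail

Step 7. The orientation of the cycloaddition may be poorly controlled, because the aryl group polarises the aryne only weakly. The furan may also lose its silyl group to fluoride before it is trapped.
- The fallback lets a halogen steer the aryne and attaches the aryl group afterwards. It sets out from 4.
- Phenol 4 is triflated (Tf2O, pyridine, CH2Cl2) to 2-bromo-4-methoxy-6-(trimethylsilyl)phenyl trifluoromethanesulfonate F1.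
- CsF in the presence of 12 releases 3-bromo-5-methoxybenzyne F2. Its strongly σ-withdrawing C–Br bond next to the triple bond sends the nucleophilic furan carbon to the remote aryne carbon much more firmly.
- The cycloadduct 8-bromo-1-(tert-butyldimethylsilyloxy)-2,6-dimethoxy-1,4-dihydro-1,4-epoxynaphthalene F3 opens to 5-bromo-4-(tert-butyldimethylsilyloxy)-3,7-dimethoxynaphthalen-1-ol F4.
- Suzuki–Miyaura coupling of F4 with 5 (Pd(OAc)2, SPhos, K3PO4, degassed toluene/H2O) comes back to the route at 15.

Step 4. The enolisable keto lactone may self-condense, and the small polar product may be lost during isolation.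
- The fallback never frees the keto lactone. It installs the ether first and the double bond second, setting out from 8.
- Lactone 8 is O-methylated (Ag2O, MeI, CH2Cl2, dark) to 3-methoxydihydrofuran-2(3H)-one F5.
- Deprotonation with LiN(i-Pr)2 in THF at −78 °C and trapping with PhSeBr give 3-methoxy-3-(phenylselanyl)dihydrofuran-2(3H)-one F6.
- H2O2 in CH2Cl2 at 0 °C forms the selenoxide 3-methoxy-3-(phenylseleninyl)dihydrofuran-2(3H)-one F7. Its syn elimination can only involve a C4 hydrogen, so it comes back to the route at 11.

Step 2. The ortho-silylphenoxide may undergo protodesilylation in hot aqueous base, or oxidative addition into the electron-rich, flanked bromide may be sluggish.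
- The fallback forms the biaryl bond before silicon is introduced, setting out from 1.
- Dibromophenol 1, used in excess so that single coupling prevails, is coupled with 5 (Pd(PPh3)4, Na2CO3, DME/H2O, 80 °C) to 2-bromo-6-(3,4-dimethoxyphenyl)-4-methoxyphenol F8.
- HMDS gives [2-bromo-6-(3,4-dimethoxyphenyl)-4-methoxyphenoxy]trimethylsilane F9.
- n-BuLi at −78 °C produces [3-(3,4-dimethoxyphenyl)-5-methoxy-2-(trimethylsilyloxy)phenyl]lithium F10. Its retro-Brook shift and an aqueous NH4Cl quench come back to the route at 6.

Further compounds
F1 | step 7 | 2-bromo-4-methoxy-6-(trimethylsilyl)phenyl trifluoromethanesulfonate | C[Si](C)(C)c1cc(OC)cc(Br)c1OS(=O)(=O)C(F)(F)F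
F2 | step 7 | 3-bromo-5-methoxybenzyne | COC1=CC#CC(Br)=C1
F3 | step 7 | 8-bromo-1-(tert-butyldimethylsilyloxy)-2,6-dimethoxy-1,4-dihydro-1,4-epoxynaphthalene (racemic) | COC1=CC2OC1(O[Si](C)(C)C(C)(C)C)c1c2cc(OC)cc1Br
F4 | step 7 | 5-bromo-4-(tert-butyldimethylsilyloxy)-3,7-dimethoxynaphthalen-1-ol | COc1cc(O)c2cc(OC)cc(Br)c2c1O[Si](C)(C)C(C)(C)C
F5 | step 4 | 3-methoxydihydrofuran-2(3H)-one (racemic) | COC1CCOC1=O
F6 | step 4 | 3-methoxy-3-(phenylselanyl)dihydrofuran-2(3H)-one (racemic) | COC1([Se]c2ccccc2)CCOC1=O
F7 | step 4 | 3-methoxy-3-(phenylseleninyl)dihydrofuran-2(3H)-one | COC1([Se](=O)c2ccccc2)CCOC1=O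
F8 | step 2 | 2-bromo-6-(3,4-dimethoxyphenyl)-4-methoxyphenol | COc1cc(Br)c(O)c(-c2ccc(OC)c(OC)c2)c1
F9 | step 2 | [2-bromo-6-(3,4-dimethoxyphenyl)-4-methoxyphenoxy]trimethylsilane | COc1cc(Br)c(O[Si](C)(C)C)c(-c2ccc(OC)c(OC)c2)c1
F10 | step 2 | [3-(3,4-dimethoxyphenyl)-5-methoxy-2-(trimethylsilyloxy)phenyl]lithium | COc1cc([Li])c(O[Si](C)(C)C)c(-c2ccc(OC)c(OC)c2)c1
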